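**Retrosynthetic overview**
1. Target 13 ⇒ global removal of three MOM ethers from 12. The C7 1,1-dimethylallyl group of 12 comes from an aromatic Claisen rearrangement of the 6-O-prenyl ether 11, where the para position is the ring fusion and is blocked.
2. Benzofuran 10 ⇒ domino Sonogashira coupling/5-endo-dig cyclisation of iodoresorcinol 8 with arylacetylene 5. The two hydroxyls of 8 are equivalent, so only one benzofuran can form.
3. Alkyne 5 ⇒ 3,5-dihydroxybenzaldehyde by MOM protection, 2,6-dibromination, double Stille prenylation and Seyferth–Gilbert homologation.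
4. Iodide 8 ⇒ phloroglucinol by mono-O-prenylation and iodination between the two hydroxyls.
5. Ring order: both benzene rings are bought; the furan ring is the only ring formed (step 7).

Assumption: the target SMILES has no stereocentre and no stereogenic double bond, so it is one achiral compound and no stereocontrol is needed.

**Route**

Step 1
Reactants: 1 3,5-dihydroxybenzaldehyde
Product: 2 3,5-bis(methoxymethoxy)benzaldehyde
Conditions: MOMCl (2.5 equiv), i-Pr2NEt, CH2Cl2, 0 °C to rt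
Reagents that add atoms: chloromethyl methyl ether, COCCl
Why: Williamson-type O-alkylation (MOM protection) of both phenols; the acetal ethers survive the later base, palladium and heat and all leave together in the last step.

Step 2
Reactants: 2 3,5-bis(methoxymethoxy)benzaldehyde
Product: 3 2,6-dibromo-3,5-bis(methoxymethoxy)benzaldehyde
Conditions: NBS (2.2 equiv), DMF, 0 °C to 40 °C
Reagents that add atoms: N-bromosuccinimide, O=C1CCC(=O)N1Br
Why: Electrophilic aromatic bromination; C2 and C6 are each para to one OMOM and ortho to the other while C4 is shielded between two OMOM groups, as in the 2,6-dibromination of 3,5-dimethoxybenzaldehyde.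

Step 3
Reactants: 3 2,6-dibromo-3,5-bis(methoxymethoxy)benzaldehyde
Product: 4 3,5-bis(methoxymethoxy)-2,6-bis(3-methylbut-2-en-1-yl)benzaldehyde
Conditions: prenyl-SnBu3 (3 equiv), Pd(PPh3)4 (10 mol %), DMF, 100 °C
Reagents that add atoms: tributyl(3-methylbut-2-en-1-yl)stannane, CCCC[Sn](CCCC)(CCCC)CC=C(C)C
Why: Double Stille coupling; the ortho-formyl aryl bromides add readily to zerovalent palladium and reductive elimination takes place at the unsubstituted allyl terminus, which gives the linear prenyl groups and leaves the aldehyde untouched.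

Step 4
Reactants: 4 3,5-bis(methoxymethoxy)-2,6-bis(3-methylbut-2-en-1-yl)benzaldehyde
Product: 5 3-ethynyl-1,5-bis(methoxymethoxy)-2,4-bis(3-methylbut-2-en-1-yl)benzene
Conditions: MeC(O)C(N2)P(O)(OMe)2, K2CO3, MeOH/THF, 0 °C to rt
Reagents that add atoms: dimethyl (1-diazo-2-oxopropyl)phosphonate, CC(=O)C(=[N+]=[N-])P(=O)(OC)OC
Why: Seyferth–Gilbert homologation in the Ohira–Bestmann variant turns the aldehyde into the terminal alkyne under mild base that MOM ethers and prenyl groups tolerate.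

Step 5
Reactants: 6 benzene-1,3,5-triol (phloroglucinol)
Product: 7 5-[(3-methylbut-2-en-1-yl)oxy]benzene-1,3-diol
Conditions: prenyl alcohol (1 equiv), 6 (3 equiv), PPh3, DIAD, THF, 0 °C to rt
Reagents that add atoms: 3-methylbut-2-en-1-ol, CC(C)=CCO
Why: Mitsunobu etherification gives O- and not C-alkylation of phloroglucinol by SN2 at the primary allylic carbon, and the excess of the symmetric triol holds the reaction at the mono-ether.

Step 6
Reactants: 7 5-[(3-methylbut-2-en-1-yl)oxy]benzene-1,3-diol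
Product: 8 2-iodo-5-[(3-methylbut-2-en-1-yl)oxy]benzene-1,3-diol
Conditions: I2 (1.0 equiv), NaHCO3, THF/H2O, 0 °C
Reagents that add atoms: iodine, II
Why: Electrophilic aromatic iodination under bicarbonate, which in resorcinols goes to the carbon between the two hydroxyls (as for 2-iodoresorcinol); this carbon is also para to the ether oxygen, and the arene reacts far faster than the alkene.

Step 7
Reactants: 8 2-iodo-5-[(3-methylbut-2-en-1-yl)oxy]benzene-1,3-diol; 5 3-ethynyl-1,5-bis(methoxymethoxy)-2,4-bis(3-methylbut-2-en-1-yl)benzene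
Product: 10 2-[3,5-bis(methoxymethoxy)-2,6-bis(3-methylbut-2-en-1-yl)phenyl]-6-[(3-methylbut-2-en-1-yl)oxy]-1-benzofuran-4-ol, via alkynylresorcinol 9 (not isolated)
Conditions: PdCl2(PPh3)2 (5 mol %), CuI (10 mol %), Et3N, DMF, rt then 80 °C, Ar
Reagents that add atoms: none
Why: Domino Sonogashira coupling/5-endo-dig heteroannulation; the two ortho hydroxyls of 8 are equivalent by symmetry, so one benzofuran forms and the other hydroxyl becomes the 4-OH.

Step 8
Reactants: 10 2-[3,5-bis(methoxymethoxy)-2,6-bis(3-methylbut-2-en-1-yl)phenyl]-6-[(3-methylbut-2-en-1-yl)oxy]-1-benzofuran-4-ol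
Product: 11 2-[3,5-bis(methoxymethoxy)-2,6-bis(3-methylbut-2-en-1-yl)phenyl]-4-(methoxymethoxy)-6-[(3-methylbut-2-en-1-yl)oxy]-1-benzofuran
Conditions: MOMCl, i-Pr2NEt, CH2Cl2, 0 °C to rt
Reagents that add atoms: chloromethyl methyl ether, COCCl
Why: MOM protection (O-alkylation) masks the 4-OH for the heating step and places a substituent next to C5.

Step 9
Reactants: 11 2-[3,5-bis(methoxymethoxy)-2,6-bis(3-methylbut-2-en-1-yl)phenyl]-4-(methoxymethoxy)-6-[(3-methylbut-2-en-1-yl)oxy]-1-benzofuran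
Product: 12 2-[3,5-bis(methoxymethoxy)-2,6-bis(3-methylbut-2-en-1-yl)phenyl]-4-(methoxymethoxy)-7-(2-methylbut-3-en-2-yl)-1-benzofuran-6-ol
Conditions: PhNEt2, 190 °C (sealed tube), 2 h
Reagents that add atoms: none
Why: Aromatic Claisen rearrangement ([3,3] shift with allyl inversion, then proton transfer back to the phenol); the para position C3a is blocked, and C7 is favoured over C5 by the higher C6–C7 bond order of the benzofuran and by the OMOM group flanking C5.

Step 10
Reactants: 12 2-[3,5-bis(methoxymethoxy)-2,6-bis(3-methylbut-2-en-1-yl)phenyl]-4-(methoxymethoxy)-7-(2-methylbut-3-en-2-yl)-1-benzofuran-6-ol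
Product: 13 2-[3,5-dihydroxy-2,6-bis(3-methylbut-2-en-1-yl)phenyl]-7-(2-methylbut-3-en-2-yl)-1-benzofuran-4,6-diol
Conditions: HCl (2 M aq, few equiv), MeOH/THF, 40 °C, degassed
Reagents that add atoms: none
Why: Acid-catalysed acetal methanolysis removes the three MOM groups as dimethoxymethane; dilute acid at 40 °C is chosen to stay below the conditions that cyclise ortho-prenyl phenols to chromans.

**Compound list**
1 | 3,5-dihydroxybenzaldehyde | O=Cc1cc(O)cc(O)c1 | starting material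
2 | 3,5-bis(methoxymethoxy)benzaldehyde | COCOc1cc(C=O)cc(OCOC)c1 | intermediate
3 | 2,6-dibromo-3,5-bis(methoxymethoxy)benzaldehyde | COCOc1cc(OCOC)c(Br)c(C=O)c1Br | intermediate
4 | 3,5-bis(methoxymethoxy)-2,6-bis(3-methylbut-2-en-1-yl)benzaldehyde | COCOc1cc(OCOC)c(CC=C(C)C)c(C=O)c1CC=C(C)C | intermediate
5 | 3-ethynyl-1,5-bis(methoxymethoxy)-2,4-bis(3-methylbut-2-en-1-yl)benzene | COCOc1cc(OCOC)c(CC=C(C)C)c(C#C)c1CC=C(C)C | intermediate
6 | benzene-1,3,5-triol (phloroglucinol) | Oc1cc(O)cc(O)c1 | starting material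
7 | 5-[(3-methylbut-2-en-1-yl)oxy]benzene-1,3-diol | CC(C)=CCOc1cc(O)cc(O)c1 | intermediate
8 | 2-iodo-5-[(3-methylbut-2-en-1-yl)oxy]benzene-1,3-diol | CC(C)=CCOc1cc(O)c(I)c(O)c1 | intermediate
9 | 2-{[3,5-bis(methoxymethoxy)-2,6-bis(3-methylbut-2-en-1-yl)phenyl]ethynyl}-5-[(3-methylbut-2-en-1-yl)oxy]benzene-1,3-diol (not isolated) | CC(C)=CCOc1cc(O)c(C#Cc2c(CC=C(C)C)c(OCOC)cc(OCOC)c2CC=C(C)C)c(O)c1 | intermediate
10 | 2-[3,5-bis(methoxymethoxy)-2,6-bis(3-methylbut-2-en-1-yl)phenyl]-6-[(3-methylbut-2-en-1-yl)oxy]-1-benzofuran-4-ol | CC(C)=CCOc1cc(O)c2cc(-c3c(CC=C(C)C)c(OCOC)cc(OCOC)c3CC=C(C)C)oc2c1 | intermediate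
11 | 2-[3,5-bis(methoxymethoxy)-2,6-bis(3-methylbut-2-en-1-yl)phenyl]-4-(methoxymethoxy)-6-[(3-methylbut-2-en-1-yl)oxy]-1-benzofuran | CC(C)=CCOc1cc(OCOC)c2cc(-c3c(CC=C(C)C)c(OCOC)cc(OCOC)c3CC=C(C)C)oc2c1 | intermediate
12 | 2-[3,5-bis(methoxymethoxy)-2,6-bis(3-methylbut-2-en-1-yl)phenyl]-4-(methoxymethoxy)-7-(2-methylbut-3-en-2-yl)-1-benzofuran-6-ol | C=CC(C)(C)c1c(O)cc(OCOC)c2cc(-c3c(CC=C(C)C)c(OCOC)cc(OCOC)c3CC=C(C)C)oc12 | intermediate
13 | 2-[3,5-dihydroxy-2,6-bis(3-methylbut-2-en-1-yl)phenyl]-7-(2-methylbut-3-en-2-yl)-1-benzofuran-4,6-diol | C=CC(C)(C)c1c(O)cc(O)c2cc(-c3c(CC=C(C)C)c(O)cc(O)c3CC=C(C)C)oc12 | target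

**Step count and risks**

Total steps: 10. Longest linear sequence: 8 (steps 1, 2, 3, 4, 7, 8, 9, 10).

The three steps most likely to fail:

- **Step 6 (site of iodination).** Every ring carbon of 7 lies between two oxygens, so some iodination between OH and the ether oxygen may compete. The fallback sets out from 7 and fixes the position by directed metalation.
  - Both hydroxyls are converted to MOM ethers (MOMCl, i-Pr2NEt, CH2Cl2) to give 1,3-bis(methoxymethoxy)-5-[(3-methylbut-2-en-1-yl)oxy]benzene F1.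
  - n-BuLi (THF, 0 °C) lithiates only between the two OMOM groups and gives {2,6-bis(methoxymethoxy)-4-[(3-methylbut-2-en-1-yl)oxy]phenyl}lithium F2.
  - Quenching with I2 at −78 °C gives 2-iodo-1,3-bis(methoxymethoxy)-5-[(3-methylbut-2-en-1-yl)oxy]benzene F3.
  - Brief methanolysis (cat. HCl, MeOH, rt) removes the two MOM groups and the route is rejoined at 8.

- **Step 7 (domino coupling).** The free, very electron-rich iodoresorcinol and the doubly ortho-substituted alkyne may couple slowly, and alkyne homocoupling may compete. The fallback sets out from 8 and separates coupling from ring closure.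
  - Acetylation (Ac2O, pyridine) gives 2-iodo-5-[(3-methylbut-2-en-1-yl)oxy]-1,3-phenylene diacetate F4.
  - Sonogashira coupling with 5 at room temperature (PdCl2(PPh3)2, CuI, Et3N, THF) stops at the isolable 2-{[3,5-bis(methoxymethoxy)-2,6-bis(3-methylbut-2-en-1-yl)phenyl]ethynyl}-5-[(3-methylbut-2-en-1-yl)oxy]-1,3-phenylene diacetate F5.
  - K2CO3 in MeOH frees 9, which is closed by warming (or with Cs2CO3 in DMF at 60 °C), and the route is rejoined at 10.

- **Step 9 (C7 against C5, and stability of the product at 190 °C).** The MOM group gives only modest steric bias, and the ortho-(1,1-dimethylallyl)phenol can react further on long heating. The fallback sets out from 10 and uses a much larger group next to C5.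
  - Silylation (i-Pr3SiCl, imidazole, DMF) gives ({2-[3,5-bis(methoxymethoxy)-2,6-bis(3-methylbut-2-en-1-yl)phenyl]-6-[(3-methylbut-2-en-1-yl)oxy]-1-benzofuran-4-yl}oxy)tri(propan-2-yl)silane F6.
  - Claisen rearrangement (PhNEt2, 190 °C) gives 2-[3,5-bis(methoxymethoxy)-2,6-bis(3-methylbut-2-en-1-yl)phenyl]-7-(2-methylbut-3-en-2-yl)-4-{[tri(propan-2-yl)silyl]oxy}-1-benzofuran-6-ol F7.
  - Bu4NF (THF, 0 °C) gives 2-[3,5-bis(methoxymethoxy)-2,6-bis(3-methylbut-2-en-1-yl)phenyl]-7-(2-methylbut-3-en-2-yl)-1-benzofuran-4,6-diol F8.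
  - Acid methanolysis as in step 10 removes the two remaining MOM groups and the route is rejoined at the target 13.

**Further compounds**
F1 | step 6 | 1,3-bis(methoxymethoxy)-5-[(3-methylbut-2-en-1-yl)oxy]benzene | COCOc1cc(OCOC)cc(OCC=C(C)C)c1
F2 | step 6 | {2,6-bis(methoxymethoxy)-4-[(3-methylbut-2-en-1-yl)oxy]phenyl}lithium | [Li]c1c(OCOC)cc(OCC=C(C)C)cc1OCOC
F3 | step 6 | 2-iodo-1,3-bis(methoxymethoxy)-5-[(3-methylbut-2-en-1-yl)oxy]benzene | COCOc1cc(OCC=C(C)C)cc(OCOC)c1I
F4 | step 7 | 2-iodo-5-[(3-methylbut-2-en-1-yl)oxy]-1,3-phenylene diacetate | CC(=O)Oc1cc(OCC=C(C)C)cc(OC(C)=O)c1I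
F5 | step 7 | 2-{[3,5-bis(methoxymethoxy)-2,6-bis(3-methylbut-2-en-1-yl)phenyl]ethynyl}-5-[(3-methylbut-2-en-1-yl)oxy]-1,3-phenylene diacetate | CC(=O)Oc1cc(OCC=C(C)C)cc(OC(C)=O)c1C#Cc1c(CC=C(C)C)c(OCOC)cc(OCOC)c1CC=C(C)C
F6 | step 9 | ({2-[3,5-bis(methoxymethoxy)-2,6-bis(3-methylbut-2-en-1-yl)phenyl]-6-[(3-methylbut-2-en-1-yl)oxy]-1-benzofuran-4-yl}oxy)tri(propan-2-yl)silane | CC(C)=CCOc1cc(O[Si](C(C)C)(C(C)C)C(C)C)c2cc(-c3c(CC=C(C)C)c(OCOC)cc(OCOC)c3CC=C(C)C)oc2c1
F7 | step 9 | 2-[3,5-bis(methoxymethoxy)-2,6-bis(3-methylbut-2-en-1-yl)phenyl]-7-(2-methylbut-3-en-2-yl)-4-{[tri(propan-2-yl)silyl]oxy}-1-benzofuran-6-ol | C=CC(C)(C)c1c(O)cc(O[Si](C(C)C)(C(C)C)C(C)C)c2cc(-c3c(CC=C(C)C)c(OCOC)cc(OCOC)c3CC=C(C)C)oc12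
F8 | step 9 | 2-[3,5-bis(methoxymethoxy)-2,6-bis(3-methylbut-2-en-1-yl)phenyl]-7-(2-methylbut-3-en-2-yl)-1-benzofuran-4,6-diol | C=CC(C)(C)c1c(O)cc(O)c2cc(-c3c(CC=C(C)C)c(OCOC)cc(OCOC)c3CC=C(C)C)oc12
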